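**Plan**

- Retrosynthesis: remove the 7-O-MOM ether, then cut the furan C2=C3 double bond (ring-closing metathesis), then the C-allyl and C-prenyl aryl–carbon bonds on ring B (two ortho-Claisen shifts from O4'), which leads back to (2S)-naringenin.
- Enabling feature: benzofuran O1, C7a, C3a and C7 are O4', C4', C5' and C3' of naringenin's ring B. The furan C2=C3 bond therefore spans a propenyl group on O4' and one on the adjacent C5', and C7 (the other ortho carbon, C3') carries the prenyl group.
- Forward order: rings A and C and the C2–aryl bond come intact from naringenin. The side chains are joined as prenyl (C3'), allyl (C5'), allyl (O4'); both allyl groups are then moved into conjugation, the furan ring is closed, and the MOM group is removed.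
- Stereochemistry: the single stereocentre, C2 (S), comes from the chiral pool. It is never broken; the steps with a free or transient 4'-phenoxide are run cold, and those with a free 4'-phenol are run neutral.

Key step: step 9

Remark: commercial (2S)-naringenin is assumed to be enantiomerically pure (to be confirmed by chiral HPLC, as for 2, 8, 12 and 18); flavanone locants are used (ring B primed), and the propenyl groups of 16 are expected as E/Z mixtures, which does not matter because their methyl-bearing ends are lost.

**Step 1**
Reactants: 1 (2S)-naringenin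
Product: 2 (2S)-5,4'-dihydroxy-7-(methoxymethoxy)flavanone
Conditions: MOMCl (1.05 equiv), iPr2NEt (1.2 equiv), THF, 0 °C
Reagents that add atoms: chloromethyl methyl ether, COCCl
Why: O-alkylation of a phenol with an α-chloro ether (MOM protection) should be selective because the 7-hydroxyl, para to the C4 carbonyl, is the most acidic phenol, the 5-hydroxyl is tied up in a hydrogen bond to C4=O and the 4'-hydroxyl is less acidic, while a hindered amine at 0 °C is too mild to open the pyranone ring.

**Step 2**
Reactants: 3 2-methylbut-3-en-2-ol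
Product: 5 methyl 2-methylbut-3-en-2-yl carbonate, via lithium 2-methylbut-3-en-2-olate 4 (not isolated)
Conditions: n-BuLi, THF, −78 °C; ClCO2Me, −78 → 0 °C
Reagents that add atoms: methyl chloroformate, COC(Cl)=O; n-butyllithium, [Li]CCCC (supplies only the lithium of 4)
Why: Acylation of a lithium alkoxide with a chloroformate (carbonate formation) is the standard way to acylate a hindered tertiary allylic alcohol.

**Step 3**
Reactants: 2 (2S)-5,4'-dihydroxy-7-(methoxymethoxy)flavanone; 5 methyl 2-methylbut-3-en-2-yl carbonate
Product: 6 (2S)-5-hydroxy-7-(methoxymethoxy)-4'-(2-methylbut-3-en-2-yloxy)flavanone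
Conditions: Pd(PPh3)4 (5 mol %), 5 (3 equiv), THF, 0 °C
Reagents that add atoms: none
Why: Tsuji–Trost O-allylation without added base: zerovalent palladium ionises 5 to a 1,1-dimethylallyl palladium cation and methyl carbonate, which loses CO2 to methoxide that deprotonates only the free 4'-phenol, and at 0 °C the phenoxide should attack the more substituted allyl terminus to give the tertiary ether.

**Step 4**
Reactants: 6 (2S)-5-hydroxy-7-(methoxymethoxy)-4'-(2-methylbut-3-en-2-yloxy)flavanone
Product: 8 (2S)-5,4'-dihydroxy-7-(methoxymethoxy)-3'-(3-methylbut-2-enyl)flavanone, via ortho-dienone 7 (not isolated)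
Conditions: PhMe, 110 °C, sealed tube
Reagents that add atoms: none
Why: Aromatic Claisen rearrangement ([3,3] shift) of a tertiary allyl aryl ether proceeds near 110 °C, delivers the chain with allylic inversion as a prenyl group to either of the two equivalent ortho carbons, and dienone 7 tautomerises to the phenol; the neutral medium keeps the ortho-prenylphenol from closing to a chromane.

**Step 5**
Reactants: 8 (2S)-5,4'-dihydroxy-7-(methoxymethoxy)-3'-(3-methylbut-2-enyl)flavanone; 9 allyl alcohol
Product: 10 (2S)-4'-(allyloxy)-5-hydroxy-7-(methoxymethoxy)-3'-(3-methylbut-2-enyl)flavanone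
Conditions: PPh3, DIAD, THF, 0 °C → rt
Reagents that add atoms: none
Why: Mitsunobu etherification alkylates the 4'-phenol (pKa near 10) with the activated primary alcohol without added base, and the chelated 5-hydroxyl is too weakly acidic and too hindered to compete.

**Step 6**
Reactants: 10 (2S)-4'-(allyloxy)-5-hydroxy-7-(methoxymethoxy)-3'-(3-methylbut-2-enyl)flavanone
Product: 12 (2S)-5'-allyl-5,4'-dihydroxy-7-(methoxymethoxy)-3'-(3-methylbut-2-enyl)flavanone, via ortho-dienone 11 (not isolated)
Conditions: 1,2-dichlorobenzene (degassed), 190 °C, microwave, shortest time for full conversion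
Reagents that add atoms: none
Why: Aromatic ortho-Claisen rearrangement moves the allyl group by a [3,3] shift to C5', the only free ortho carbon, and dienone 11 tautomerises to the phenol; a shift to the prenyl-bearing C3' gives a blocked dienone that can only revert or pass on to the same product, so carbon is delivered to ring B alone.

**Step 7**
Reactants: 12 (2S)-5'-allyl-5,4'-dihydroxy-7-(methoxymethoxy)-3'-(3-methylbut-2-enyl)flavanone; 9 allyl alcohol
Product: 13 (2S)-5'-allyl-4'-(allyloxy)-5-hydroxy-7-(methoxymethoxy)-3'-(3-methylbut-2-enyl)flavanone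
Conditions: PPh3, DIAD, THF (0.5 M), 0 °C → rt
Reagents that add atoms: none
Why: Mitsunobu etherification also works on 2,6-disubstituted phenols at high concentration and again avoids the base and heat of a Williamson alkylation, which would endanger C2.

**Step 8**
Reactants: 13 (2S)-5'-allyl-4'-(allyloxy)-5-hydroxy-7-(methoxymethoxy)-3'-(3-methylbut-2-enyl)flavanone
Product: 16 (2S)-5-hydroxy-7-(methoxymethoxy)-3'-(3-methylbut-2-enyl)-5'-(prop-1-enyl)-4'-(prop-1-enyloxy)flavanone (E/Z mixture), via O-propenyl C-allyl isomer 14 (not isolated), via O-allyl C-propenyl isomer 15 (not isolated)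
Conditions: RuClH(CO)(PPh3)3 (5 mol %), PhMe, 80 °C
Reagents that add atoms: none
Why: Ruthenium hydride catalysed double-bond migration (hydrometalation, then β-hydride elimination) moves each terminal allyl alkene one position into conjugation with oxygen or with the arene, through either mono-isomerised compound 14 or 15, while the trisubstituted prenyl alkene inserts into the hindered Ru–H far more slowly and should stay in place.

**Step 9**
Reactants: 16 (2S)-5-hydroxy-7-(methoxymethoxy)-3'-(3-methylbut-2-enyl)-5'-(prop-1-enyl)-4'-(prop-1-enyloxy)flavanone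
Product: 17 (2S)-5-hydroxy-7-(methoxymethoxy)-2-[7-(3-methylbut-2-enyl)-1-benzofuran-5-yl]chroman-4-one
Conditions: RuCl2(=CHPh)(PCy3)(H2IMes) (second-generation Grubbs catalyst, H2IMes = 1,3-dimesitylimidazolidin-2-ylidene, 5 mol %), 2,6-dichloro-1,4-benzoquinone (10 mol %), PhMe (0.01 M, degassed), 80 °C
Reagents that add atoms: none
Why: This is ring-closing olefin metathesis of the kind known for 2-(prop-1-enyl)phenyl prop-1-enyl ethers, which give benzofurans. The ruthenium benzylidene should first exchange with the styrenyl C5'-propenyl group, the most accessible alkene that is not an enol ether, placing the carbene on the carbon that becomes C3; [2+2] addition to the neighbouring O4'-propenyl group and cycloreversion of the ruthenacyclobutane then form the C2=C3 bond and expel a ruthenium ethylidene, which carries the chain and leaves as but-2-ene. The furan thus closes as a five-membered ring by metathesis between two groups held on adjacent ring-B atoms (C5' and O4'), and the aromatic stabilisation of the benzofuran makes the closure irreversible. No stereocentre is formed, and C2 is untouched because the medium is neutral and aprotic and no free 4'-phenol is present. The selectivity needed is for the two 1,2-disubstituted propenyl groups over the trisubstituted prenyl alkene: a carbene at C5' cannot reach the prenyl group at C3' (meta), and the only competing closure, O4'-propenyl onto prenyl to a six-membered 4H-chromene, requires metathesis at a trisubstituted alkene and gains no aromaticity. The benzoquinone additive removes ruthenium hydrides that could otherwise move the prenyl double bond.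

**Step 10**
Reactants: 17 (2S)-5-hydroxy-7-(methoxymethoxy)-2-[7-(3-methylbut-2-enyl)-1-benzofuran-5-yl]chroman-4-one
Product: 18 (2S)-5,7-dihydroxy-2-[7-(3-methylbut-2-enyl)-1-benzofuran-5-yl]chroman-4-one
Conditions: HCl (1.25 M in MeOH), 40 °C
Reagents that add atoms: none
Why: Acid-catalysed acetal exchange (solvolysis of the MOM ether) frees the 7-hydroxyl under conditions that a benzofuran, a flavanone and a prenyl group with no neighbouring free phenol should tolerate.

**Compound list**

1 | (2S)-naringenin | Oc1ccc([C@@H]2CC(=O)c3c(O)cc(O)cc3O2)cc1 | starting material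
2 | (2S)-5,4'-dihydroxy-7-(methoxymethoxy)flavanone | Oc1ccc([C@@H]2CC(=O)c3c(O)cc(OCOC)cc3O2)cc1 | intermediate
3 | 2-methylbut-3-en-2-ol | CC(C)(O)C=C | starting material
4 | lithium 2-methylbut-3-en-2-olate (formed in the flask, not isolated) | [Li+].[O-]C(C)(C)C=C | intermediate
5 | methyl 2-methylbut-3-en-2-yl carbonate | COC(=O)OC(C)(C)C=C | intermediate
6 | (2S)-5-hydroxy-7-(methoxymethoxy)-4'-(2-methylbut-3-en-2-yloxy)flavanone | C=CC(C)(C)Oc1ccc([C@@H]2CC(=O)c3c(O)cc(OCOC)cc3O2)cc1 | intermediate
7 | ortho-dienone, (2S)-5-hydroxy-7-(methoxymethoxy)-2-[3-(3-methylbut-2-enyl)-4-oxocyclohexa-1,5-dien-1-yl]chroman-4-one, either configuration at the ring sp3 carbon (not isolated) | CC(C)=CCC1C=C([C@@H]2CC(=O)c3c(O)cc(OCOC)cc3O2)C=CC1=O | intermediate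
8 | (2S)-5,4'-dihydroxy-7-(methoxymethoxy)-3'-(3-methylbut-2-enyl)flavanone | CC(C)=CCc1cc([C@@H]2CC(=O)c3c(O)cc(OCOC)cc3O2)ccc1O | intermediate
9 | allyl alcohol | C=CCO | starting material
10 | (2S)-4'-(allyloxy)-5-hydroxy-7-(methoxymethoxy)-3'-(3-methylbut-2-enyl)flavanone | CC(C)=CCc1cc([C@@H]2CC(=O)c3c(O)cc(OCOC)cc3O2)ccc1OCC=C | intermediate
11 | ortho-dienone, (2S)-2-[3-allyl-5-(3-methylbut-2-enyl)-4-oxocyclohexa-1,5-dien-1-yl]-5-hydroxy-7-(methoxymethoxy)chroman-4-one, either configuration at the ring sp3 carbon (not isolated) | C=CCC1C=C([C@@H]2CC(=O)c3c(O)cc(OCOC)cc3O2)C=C(CC=C(C)C)C1=O | intermediate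
12 | (2S)-5'-allyl-5,4'-dihydroxy-7-(methoxymethoxy)-3'-(3-methylbut-2-enyl)flavanone | CC(C)=CCc1cc([C@@H]2CC(=O)c3c(O)cc(OCOC)cc3O2)cc(CC=C)c1O | intermediate
13 | (2S)-5'-allyl-4'-(allyloxy)-5-hydroxy-7-(methoxymethoxy)-3'-(3-methylbut-2-enyl)flavanone | CC(C)=CCc1cc([C@@H]2CC(=O)c3c(O)cc(OCOC)cc3O2)cc(CC=C)c1OCC=C | intermediate
14 | (2S)-5'-allyl-5-hydroxy-7-(methoxymethoxy)-3'-(3-methylbut-2-enyl)-4'-(prop-1-enyloxy)flavanone, E/Z mixture (not isolated) | CC(C)=CCc1cc([C@@H]2CC(=O)c3c(O)cc(OCOC)cc3O2)cc(CC=C)c1OC=CC | intermediate
15 | (2S)-4'-(allyloxy)-5-hydroxy-7-(methoxymethoxy)-3'-(3-methylbut-2-enyl)-5'-(prop-1-enyl)flavanone, E/Z mixture (not isolated) | CC(C)=CCc1cc([C@@H]2CC(=O)c3c(O)cc(OCOC)cc3O2)cc(C=CC)c1OCC=C | intermediate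
16 | (2S)-5-hydroxy-7-(methoxymethoxy)-3'-(3-methylbut-2-enyl)-5'-(prop-1-enyl)-4'-(prop-1-enyloxy)flavanone, E/Z mixture at both propenyl groups | CC(C)=CCc1cc([C@@H]2CC(=O)c3c(O)cc(OCOC)cc3O2)cc(C=CC)c1OC=CC | intermediate
17 | (2S)-5-hydroxy-7-(methoxymethoxy)-2-[7-(3-methylbut-2-enyl)-1-benzofuran-5-yl]chroman-4-one | CC(C)=CCc1cc([C@@H]2CC(=O)c3c(O)cc(OCOC)cc3O2)cc2ccoc12 | intermediate
18 | (2S)-5,7-dihydroxy-2-[7-(3-methylbut-2-enyl)-1-benzofuran-5-yl]chroman-4-one | CC(C)=CCc1cc([C@@H]2CC(=O)c3c(O)cc(O)cc3O2)cc2ccoc12 | target

**Step count**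

Total: 10 steps. Longest linear sequence: 9 steps (steps 1 and 3–10 from naringenin); step 2 is a one-step side branch.

**Steps most likely to fail**

Step 6. At 190 °C the freshly formed 4'-phenol may reversibly open the pyranone ring at C2–O1, eroding the enantiomeric purity, and may add across the neighbouring prenyl or allyl alkene. The fallback sets out from 10 and comes back at 12. It runs the rearrangement as a capture process, so that the phenol never exists free while hot. 10 would be heated in 1,2-dichlorobenzene at 190 °C with N,O-bis(trimethylsilyl)acetamide (3 equiv). This first silylates the chelated hydroxyl to give the 5-O-trimethylsilyl ether of 10 F1. The phenol released by the [3,3] shift is then silylated as it forms, giving the 5,4'-bis(trimethylsilyl) ether of 12 F2. Brief stirring in methanol with a trace of citric acid at room temperature should return 12 without its 4'-phenol having been exposed to heat.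

Step 9. The catalyst may rest as an alkoxy-substituted carbene on the enol ether and turn over slowly. That carbene may then be intercepted by the prenyl alkene (six-membered closure), or decompose to hydrides that shift the prenyl double bond. The fallback sets out from 13 and comes back at 17. It takes the trisubstituted alkene out of play before any ruthenium is used.
- mCPBA (1 equiv, NaHCO3, CH2Cl2, 0 °C) should epoxidise only the electron-rich trisubstituted alkene of 13, giving the 3'-[(3,3-dimethyloxiran-2-yl)methyl] analogue of 13 F3 (either epoxide configuration).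
- RuClH(CO)(PPh3)3 in toluene at 80 °C would give the corresponding bis(propenyl) epoxide F4.
- Ring-closing metathesis under the conditions of step 9 would give the 7-[(3,3-dimethyloxiran-2-yl)methyl]benzofuran F5.
- Deoxygenation of the epoxide with the low-valent tungsten reagent from WCl6 and n-BuLi (2 equiv) in THF, −78 °C → rt, a method that tolerates ketones and free hydroxyls, should restore the prenyl alkene and give 17.

Step 3. The phenoxide may attack the unsubstituted allyl terminus, or the palladium may re-ionise the tertiary ether, draining material into the linear prenyl ether, whose Claisen product would be the wrong (1,1-dimethylallyl) isomer. The fallback sets out from 2 and comes back at 6. It replaces the ambident allyl cation by a propargyl electrophile that can only give the tertiary ether. 2 would be treated with 3-chloro-3-methylbut-1-yne, CuCl2 (1 mol %) and DBU in MeCN at −10 to 0 °C (copper-catalysed O-propargylation, kept cold and short to protect C2). This gives (2S)-5-hydroxy-7-(methoxymethoxy)-4'-(2-methylbut-3-yn-2-yloxy)flavanone F6. Semi-hydrogenation (H2, 1 atm, Pd/CaCO3 poisoned with Pb(OAc)2, quinoline, EtOAc, rt) then reduces the terminal alkyne to the alkene and gives 6.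

**Further compounds**

F1 | step 6 | (2S)-4'-(allyloxy)-7-(methoxymethoxy)-3'-(3-methylbut-2-enyl)-5-(trimethylsilyloxy)flavanone | CC(C)=CCc1cc([C@@H]2CC(=O)c3c(O[Si](C)(C)C)cc(OCOC)cc3O2)ccc1OCC=C
F2 | step 6 | (2S)-5'-allyl-7-(methoxymethoxy)-3'-(3-methylbut-2-enyl)-5,4'-bis(trimethylsilyloxy)flavanone | CC(C)=CCc1cc([C@@H]2CC(=O)c3c(O[Si](C)(C)C)cc(OCOC)cc3O2)cc(CC=C)c1O[Si](C)(C)C
F3 | step 9 | (2S)-5'-allyl-4'-(allyloxy)-3'-[(3,3-dimethyloxiran-2-yl)methyl]-5-hydroxy-7-(methoxymethoxy)flavanone, either epoxide configuration | CC1(C)OC1Cc1cc([C@@H]2CC(=O)c3c(O)cc(OCOC)cc3O2)cc(CC=C)c1OCC=C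
F4 | step 9 | (2S)-3'-[(3,3-dimethyloxiran-2-yl)methyl]-5-hydroxy-7-(methoxymethoxy)-5'-(prop-1-enyl)-4'-(prop-1-enyloxy)flavanone, E/Z mixture | CC1(C)OC1Cc1cc([C@@H]2CC(=O)c3c(O)cc(OCOC)cc3O2)cc(C=CC)c1OC=CC
F5 | step 9 | (2S)-2-{7-[(3,3-dimethyloxiran-2-yl)methyl]-1-benzofuran-5-yl}-5-hydroxy-7-(methoxymethoxy)chroman-4-one | CC1(C)OC1Cc1cc([C@@H]2CC(=O)c3c(O)cc(OCOC)cc3O2)cc2ccoc12
F6 | step 3 | (2S)-5-hydroxy-7-(methoxymethoxy)-4'-(2-methylbut-3-yn-2-yloxy)flavanone | C#CC(C)(C)Oc1ccc([C@@H]2CC(=O)c3c(O)cc(OCOC)cc3O2)cc1
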